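The heptane chain is numbered from C1, bonded to the methoxycatechol ring A, to C7, bonded to the 4-hydroxyphenyl ring B. The feature exploited is the latent symmetry of C2–C7: joined by an extra C7–C2 bond, these six carbons with their syn oxygens on C3 and C5 become a meso cis-3,5-bis(silyloxy)cyclohexanone (carbonyl C7, mirror plane through C7 and C4). A single catalyst-controlled Baeyer–Villiger oxidation puts oxygen into the C7–C2 bond alone, which expands the ring to a lactone, fixes the absolute configuration at C3 and C5 and makes the chain ends different. Ring A with C1 is then attached at C2 by Wittig olefination, ring B at C7 by Grignard addition.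

Key step: step 3

Remarks on the chemistry
- The target is the (3R,5S) syn-diol. No structural error was found: the lactone that maps onto it is the (4R,6S) enantiomer, in which lactone C2 is chain C7 and lactone C7 is chain C2.
- Assumption: the sense of induction of the chiral catalyst in step 3 cannot be predicted for this substrate. A preliminary run is assumed to identify the ligand antipode that gives the (4R,6S) lactone; both antipodes are accessible.
- C7 is taken to the aldehyde level before ring B is added, and the benzylic oxygen formed there is acetylated. A 4-oxygenated aryl ketone at C7 would resist hydrogenolysis, and an aryl organometallic could add twice to the lactone.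
- The diol stays protected as the bis(tert-butyldimethylsilyl) ether until the last step, so that no free hydroxyl at C3 can cyclise onto a benzylic C7 electrophile.
- The phosphonium salt from steps 6–8 is prepared in advance, so that the aldehyde from step 5 is used without storage.

Step 1
Reactants: 1 cis,cis-cyclohexane-1,3,5-triol (all three hydroxyls on one face; meso)
Product: 2 all-cis-3,5-bis(tert-butyldimethylsilyloxy)cyclohexan-1-ol (meso)
Conditions: TBSCl (2.05 equiv), imidazole (4.5 equiv), DMF, 0 °C to rt; chromatography (mono- and tris-silyl ethers recycled)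
Reagents that add atoms: tert-butyldimethylsilyl chloride, CC(C)(C)[Si](C)(C)Cl
Why: Imidazole-promoted silylation of secondary alcohols; the three hydroxyls are equivalent, so the bis-ether is taken from a statistical mixture, and no stereocentre is touched, the all-cis relationship of 1 being carried over.

Step 2
Reactants: 2 all-cis-3,5-bis(tert-butyldimethylsilyloxy)cyclohexan-1-ol
Product: 3 cis-3,5-bis(tert-butyldimethylsilyloxy)cyclohexan-1-one (meso; 3R,5S)
Conditions: Dess–Martin periodinane (1.2 equiv), CH2Cl2, 0 °C to rt; aq. Na2S2O3/NaHCO3 work-up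
Reagents that add atoms: none
Why: Dess–Martin oxidation of a secondary alcohol under non-basic conditions, which should not trigger β-elimination of the silyloxy groups and leaves both stereocentres untouched.

Step 3
Reactants: 3 cis-3,5-bis(tert-butyldimethylsilyloxy)cyclohexan-1-one
Product: 5 (4R,6S)-4,6-bis(tert-butyldimethylsilyloxy)oxepan-2-one, via Criegee peroxyhemiketal 4 (not isolated)
Conditions: mCPBA (1.1 equiv), Sc(OTf)3 (5 mol%), chiral twofold-symmetric N,N'-dioxide ligand (6 mol%; propane-1,3-diyl-linked pipecolic acid N-oxide bis(2,6-diisopropylanilide), antipode as assumed above), EtOAc, −20 °C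
Reagents that add atoms: meta-chloroperoxybenzoic acid, OOC(=O)c1cccc(Cl)c1
Why: The peracid adds to the Sc-bound carbonyl C7 to give the Criegee adduct 4, and within the chiral pocket of the ligand only the C7–C2 bond can lie antiperiplanar to the breaking O–O bond, so C2 migrates from carbon to oxygen as 3-chlorobenzoate leaves. The closest known reaction type is the catalytic enantioselective Baeyer–Villiger desymmetrisation of prochiral 4-substituted and meso cis-3,5-disubstituted cyclohexanones by chiral Lewis acid–peracid systems or by Baeyer–Villiger monooxygenases. The oxepanone ring is not formed by a cyclisation; it arises by expansion of the six-membered ring through this 1,2-shift, with retention at the migrating carbon C2. No new stereocentre is created: C3 and C5 already exist and are cis in 3, and their absolute configuration in 5 is dictated solely by the catalyst's choice between the enantiotopic bonds C7–C2 and C7–C6. The selectivity needed is therefore enantiotopic-bond selection only, and the substrate secures the rest, since both α-carbons are unbranched CH2 groups of equal migratory aptitude (no regiochemical bias) and the cis relationship cannot change. The bulky, weakly coordinating silyl ethers should keep the ketone monodentate on the metal, and the non-basic medium should not provoke β-elimination of silanol.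

Step 4
Reactants: 5 (4R,6S)-4,6-bis(tert-butyldimethylsilyloxy)oxepan-2-one
Product: 6 (3R,5S)-3,5-bis(tert-butyldimethylsilyloxy)-6-hydroxy-N-methoxy-N-methylhexanamide
Conditions: MeNH(OMe)·HCl (3 equiv), AlMe3 (3 equiv), CH2Cl2, 0 °C to rt; aq. KNaC4H4O6 work-up
Reagents that add atoms: N,O-dimethylhydroxylamine hydrochloride, CNOC.Cl
Why: Aluminium amide aminolysis of a lactone (Weinreb amide formation) cleaves only the acyl C7–O bond, so C2 is released as the primary alcohol and C7 is held at the acyl level without touching C3 or C5, and the Lewis-acidic, alkoxide-free medium should not induce silyl migration from the C3 oxygen to the C2 oxygen.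

Step 5
Reactants: 6 (3R,5S)-3,5-bis(tert-butyldimethylsilyloxy)-6-hydroxy-N-methoxy-N-methylhexanamide
Product: 7 (3R,5S)-3,5-bis(tert-butyldimethylsilyloxy)-N-methoxy-N-methyl-6-oxohexanamide
Conditions: Dess–Martin periodinane (1.3 equiv), CH2Cl2, 0 °C to rt; crude aldehyde used at once in step 9
Reagents that add atoms: none
Why: Dess–Martin oxidation of the primary alcohol at C2 to the aldehyde under neutral conditions, which should leave the α-silyloxy stereocentre C3 unepimerised and the amide untouched.

Step 6
Reactants: 8 3,4-dihydroxy-5-methoxybenzaldehyde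
Product: 9 3,4-bis(benzyloxy)-5-methoxybenzaldehyde
Conditions: BnBr (2.3 equiv), K2CO3 (2.5 equiv), DMF, 60 °C
Reagents that add atoms: benzyl bromide, BrCc1ccccc1
Why: Williamson ether synthesis on both phenols, giving benzyl ethers that survive the ylide, hydride and Grignard steps and are removed by the hydrogenation in step 12.

Step 7
Reactants: 9 3,4-bis(benzyloxy)-5-methoxybenzaldehyde
Product: 10 [3,4-bis(benzyloxy)-5-methoxyphenyl]methanol
Conditions: NaBH4, MeOH/THF, 0 °C
Reagents that add atoms: none
Why: Borohydride reduction of an aromatic aldehyde to the benzylic alcohol, with the aryl ethers inert.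

Step 8
Reactants: 10 [3,4-bis(benzyloxy)-5-methoxyphenyl]methanol
Product: 11 {[3,4-bis(benzyloxy)-5-methoxyphenyl]methyl}triphenylphosphonium bromide
Conditions: PPh3·HBr (1.05 equiv), MeCN, reflux
Reagents that add atoms: triphenylphosphine hydrobromide, Br.c1ccc(cc1)P(c1ccccc1)c1ccccc1
Why: Electron-rich benzylic alcohols are converted directly into benzylphosphonium salts by triphenylphosphine hydrobromide (acid-assisted ionisation of the benzylic C–O bond, then quaternisation of the phosphine), with water as the only by-product.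

Step 9
Reactants: 11 {[3,4-bis(benzyloxy)-5-methoxyphenyl]methyl}triphenylphosphonium bromide; 7 (3R,5S)-3,5-bis(tert-butyldimethylsilyloxy)-N-methoxy-N-methyl-6-oxohexanamide
Product: 13 (3R,5S)-7-[3,4-bis(benzyloxy)-5-methoxyphenyl]-3,5-bis(tert-butyldimethylsilyloxy)-N-methoxy-N-methylhept-6-enamide (E/Z mixture), via benzylidene ylide 12 (not isolated)
Conditions: 11 (1.2 equiv), NaN(SiMe3)2 (1.15 equiv), THF, −78 to 0 °C; then 7, −78 to 0 °C
Reagents that add atoms: none
Why: Wittig olefination of the aldehyde with a semi-stabilised benzylidene ylide forms C1=C2 (geometry irrelevant, since the alkene is hydrogenated in step 12); the preformed, only moderately basic ylide at low temperature should leave C3 unepimerised and the amide untouched.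

Step 10
Reactants: 13 (3R,5S)-7-[3,4-bis(benzyloxy)-5-methoxyphenyl]-3,5-bis(tert-butyldimethylsilyloxy)-N-methoxy-N-methylhept-6-enamide
Product: 14 (3R,5S)-7-[3,4-bis(benzyloxy)-5-methoxyphenyl]-3,5-bis(tert-butyldimethylsilyloxy)hept-6-enal (E/Z mixture)
Conditions: i-Bu2AlH (1.5 equiv), THF, −78 °C; aq. KNaC4H4O6 work-up
Reagents that add atoms: none
Why: Hydride reduction of an N-methoxy-N-methylamide stops at the aldehyde because the chelated tetrahedral aluminium adduct survives until aqueous work-up, and the styrene, benzyl ethers and silyl ethers are inert at −78 °C.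

Step 11
Reactants: 14 (3R,5S)-7-[3,4-bis(benzyloxy)-5-methoxyphenyl]-3,5-bis(tert-butyldimethylsilyloxy)hept-6-enal; 15 1-(benzyloxy)-4-bromobenzene
Product: 18 (3S,5S)-7-[3,4-bis(benzyloxy)-5-methoxyphenyl]-1-[4-(benzyloxy)phenyl]-3,5-bis(tert-butyldimethylsilyloxy)hept-6-en-1-yl acetate (both epimers at the acetoxy carbon; E/Z mixture), via 4-(benzyloxy)phenylmagnesium bromide 16 (not isolated), via bromomagnesium C7-alkoxide 17 (not isolated)
Conditions: 15 (1.4 equiv), Mg, THF, rt to 40 °C; added to 14, THF, −78 to −20 °C; then Ac2O (3 equiv), DMAP (cat.), −20 °C to rt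
Reagents that add atoms: acetic anhydride, CC(=O)OC(C)=O
Why: Grignard addition to the aldehyde forms the C7–aryl bond and the magnesium alkoxide is acetylated in the same flask while cold, before any oxygen-to-oxygen silyl transfer; the new C7 centre is formed without control, which is irrelevant because it is erased in step 12.

Step 12
Reactants: 18 (3S,5S)-7-[3,4-bis(benzyloxy)-5-methoxyphenyl]-1-[4-(benzyloxy)phenyl]-3,5-bis(tert-butyldimethylsilyloxy)hept-6-en-1-yl acetate
Product: 19 5-[(3R,5S)-3,5-bis(tert-butyldimethylsilyloxy)-7-(4-hydroxyphenyl)heptyl]-3-methoxybenzene-1,2-diol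
Conditions: H2 (1–3 atm), 10% Pd/C, EtOAc, rt
Reagents that add atoms: none
Why: Heterogeneous catalytic hydrogenation should saturate C1=C2, hydrogenolyse the three aryl benzyl ethers and cleave the benzylic C7–OAc bond (benzylic ester hydrogenolysis, assisted by the para oxygen of ring B), which removes the stereorandom C7 centre while the silyl ethers at C3 and C5 stay in place in the aprotic solvent.

Step 13
Reactants: 19 5-[(3R,5S)-3,5-bis(tert-butyldimethylsilyloxy)-7-(4-hydroxyphenyl)heptyl]-3-methoxybenzene-1,2-diol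
Product: 20 5-[(3R,5S)-3,5-dihydroxy-7-(4-hydroxyphenyl)heptyl]-3-methoxybenzene-1,2-diol (the target)
Conditions: HF·pyridine, THF/pyridine, 0 °C to rt, under argon
Reagents that add atoms: none
Why: Fluoride-mediated cleavage of the two secondary silyl ethers under mildly acidic conditions that the air-sensitive catechol tolerates; only Si–O bonds break, so the syn (3R,5S) configuration is retained.

Compound list
1 | cis,cis-cyclohexane-1,3,5-triol (all-cis, meso) | O[C@H]1C[C@@H](O)C[C@@H](O)C1 | starting material
2 | all-cis-3,5-bis(tert-butyldimethylsilyloxy)cyclohexan-1-ol (meso) | O[C@H]1C[C@@H](O[Si](C)(C)C(C)(C)C)C[C@@H](O[Si](C)(C)C(C)(C)C)C1 | intermediate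
3 | cis-3,5-bis(tert-butyldimethylsilyloxy)cyclohexan-1-one (meso; 3R,5S) | O=C1C[C@@H](O[Si](C)(C)C(C)(C)C)C[C@@H](O[Si](C)(C)C(C)(C)C)C1 | intermediate
4 | Criegee adduct, 1-hydroxy-cis-3,5-bis(tert-butyldimethylsilyloxy)cyclohexyl 3-chloroperoxybenzoate (metal-bound in the flask; configuration at the peroxy-bearing carbon not defined) | OC1(OOC(=O)c2cccc(Cl)c2)C[C@@H](O[Si](C)(C)C(C)(C)C)C[C@@H](O[Si](C)(C)C(C)(C)C)C1 | intermediate (not isolated)
5 | (4R,6S)-4,6-bis(tert-butyldimethylsilyloxy)oxepan-2-one | O1C[C@@H](O[Si](C)(C)C(C)(C)C)C[C@@H](O[Si](C)(C)C(C)(C)C)CC1=O | intermediate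
6 | (3R,5S)-3,5-bis(tert-butyldimethylsilyloxy)-6-hydroxy-N-methoxy-N-methylhexanamide | OC[C@@H](O[Si](C)(C)C(C)(C)C)C[C@@H](O[Si](C)(C)C(C)(C)C)CC(=O)N(C)OC | intermediate
7 | (3R,5S)-3,5-bis(tert-butyldimethylsilyloxy)-N-methoxy-N-methyl-6-oxohexanamide | O=C[C@@H](O[Si](C)(C)C(C)(C)C)C[C@@H](O[Si](C)(C)C(C)(C)C)CC(=O)N(C)OC | intermediate
8 | 3,4-dihydroxy-5-methoxybenzaldehyde | COc1cc(C=O)cc(O)c1O | starting material
9 | 3,4-bis(benzyloxy)-5-methoxybenzaldehyde | COc1cc(C=O)cc(OCc2ccccc2)c1OCc1ccccc1 | intermediate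
10 | [3,4-bis(benzyloxy)-5-methoxyphenyl]methanol | COc1cc(CO)cc(OCc2ccccc2)c1OCc1ccccc1 | intermediate
11 | {[3,4-bis(benzyloxy)-5-methoxyphenyl]methyl}triphenylphosphonium bromide | COc1cc(C[P+](c2ccccc2)(c2ccccc2)c2ccccc2)cc(OCc2ccccc2)c1OCc1ccccc1.[Br-] | intermediate
12 | [3,4-bis(benzyloxy)-5-methoxybenzylidene]triphenylphosphorane | COc1cc(C=P(c2ccccc2)(c2ccccc2)c2ccccc2)cc(OCc2ccccc2)c1OCc1ccccc1 | intermediate (not isolated)
13 | (3R,5S)-7-[3,4-bis(benzyloxy)-5-methoxyphenyl]-3,5-bis(tert-butyldimethylsilyloxy)-N-methoxy-N-methylhept-6-enamide (E/Z mixture) | COc1cc(C=C[C@@H](O[Si](C)(C)C(C)(C)C)C[C@@H](O[Si](C)(C)C(C)(C)C)CC(=O)N(C)OC)cc(OCc2ccccc2)c1OCc1ccccc1 | intermediate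
14 | (3R,5S)-7-[3,4-bis(benzyloxy)-5-methoxyphenyl]-3,5-bis(tert-butyldimethylsilyloxy)hept-6-enal (E/Z mixture) | COc1cc(C=C[C@@H](O[Si](C)(C)C(C)(C)C)C[C@@H](O[Si](C)(C)C(C)(C)C)CC=O)cc(OCc2ccccc2)c1OCc1ccccc1 | intermediate
15 | 1-(benzyloxy)-4-bromobenzene | Brc1ccc(OCc2ccccc2)cc1 | starting material
16 | 4-(benzyloxy)phenylmagnesium bromide | Br[Mg]c1ccc(OCc2ccccc2)cc1 | intermediate (not isolated)
17 | bromomagnesium alkoxide of (3S,5S)-7-[3,4-bis(benzyloxy)-5-methoxyphenyl]-1-[4-(benzyloxy)phenyl]-3,5-bis(tert-butyldimethylsilyloxy)hept-6-en-1-ol (both C7 epimers) | COc1cc(C=C[C@@H](O[Si](C)(C)C(C)(C)C)C[C@@H](O[Si](C)(C)C(C)(C)C)CC(O[Mg]Br)c2ccc(OCc3ccccc3)cc2)cc(OCc2ccccc2)c1OCc1ccccc1 | intermediate (not isolated)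
18 | (3S,5S)-7-[3,4-bis(benzyloxy)-5-methoxyphenyl]-1-[4-(benzyloxy)phenyl]-3,5-bis(tert-butyldimethylsilyloxy)hept-6-en-1-yl acetate (both epimers at the acetoxy carbon; E/Z mixture) | COc1cc(C=C[C@@H](O[Si](C)(C)C(C)(C)C)C[C@@H](O[Si](C)(C)C(C)(C)C)CC(OC(C)=O)c2ccc(OCc3ccccc3)cc2)cc(OCc2ccccc2)c1OCc1ccccc1 | intermediate
19 | 5-[(3R,5S)-3,5-bis(tert-butyldimethylsilyloxy)-7-(4-hydroxyphenyl)heptyl]-3-methoxybenzene-1,2-diol | COc1cc(CC[C@@H](O[Si](C)(C)C(C)(C)C)C[C@@H](O[Si](C)(C)C(C)(C)C)CCc2ccc(O)cc2)cc(O)c1O | intermediate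
20 | 5-[(3R,5S)-3,5-dihydroxy-7-(4-hydroxyphenyl)heptyl]-3-methoxybenzene-1,2-diol | COc1cc(CC[C@@H](O)C[C@@H](O)CCc2ccc(O)cc2)cc(O)c1O | target

Total step count: 13. Longest linear sequence: 10 steps (steps 1–5 and 9–13, from triol 1).

Steps most likely to fail

1. Step 3. The catalyst may discriminate poorly between the enantiotopic bonds C7–C2 and C7–C6, because the silyloxy groups sit β to the carbonyl and may steer the Criegee adduct differently from simple alkyl groups. The Lewis acid may also induce elimination of silanol. Changing ligand or switching to a Baeyer–Villiger monooxygenase would only change conditions. The fallback distinguishes the enantiotopic α-protons instead and sets out from ketone 3. Deprotonation with lithium (S,S)-bis(1-phenylethyl)amide (or its antipode, whichever removes the axial proton at C2) in THF at −100 °C, with TMSCl and LiCl present as internal quench, should give (3S,5R)-3,5-bis(tert-butyldimethylsilyloxy)-1-(trimethylsilyloxy)cyclohex-1-ene F1, whose enol double bond is C7=C2. Ozonolysis in CH2Cl2/MeOH at −78 °C followed by NaBH4 should cleave that double bond to (3R,5S)-3,5-bis(tert-butyldimethylsilyloxy)-6-hydroxyhexanoic acid F2. Coupling with MeNH(OMe)·HCl (EDC·HCl, HOBt, N-methylmorpholine, CH2Cl2) rejoins the route at 6.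

2. Step 12. The C7–O hydrogenolysis may stall after the fast alkene saturation and debenzylation, or the allylic C3–O bond may be cleaved reductively before C1=C2 is saturated. The fallback brings C7 to the CH2 level before ring B is attached and sets out from aldehyde 14. NaBH4 in MeOH/THF at 0 °C should give (3S,5S)-7-[3,4-bis(benzyloxy)-5-methoxyphenyl]-3,5-bis(tert-butyldimethylsilyloxy)hept-6-en-1-ol F3. TsCl, Et3N and DMAP in CH2Cl2 should give (3S,5S)-7-[3,4-bis(benzyloxy)-5-methoxyphenyl]-3,5-bis(tert-butyldimethylsilyloxy)hept-6-en-1-yl 4-methylbenzenesulfonate F4. Copper-catalysed Kochi-type coupling with Grignard reagent 16 (Li2CuCl4 cat., THF, −20 °C to rt) should give (3S,5S)-1-[3,4-bis(benzyloxy)-5-methoxyphenyl]-7-[4-(benzyloxy)phenyl]-3,5-bis(tert-butyldimethylsilyloxy)hept-1-ene F5. Hydrogenation (H2, Pd/C, EtOAc), now only alkene saturation and O-debenzylation, rejoins the route at 19.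

3. Step 9. The base may epimerise C3 of the α-silyloxy aldehyde before olefination, which would erode the syn relationship. The fallback forms C1=C2 by metathesis under non-basic conditions and sets out from aldehyde 7 and aldehyde 9. Methylenation of 7 with Zn, CH2Br2 and TiCl4 in THF/CH2Cl2 at 0 °C should give (3R,5S)-3,5-bis(tert-butyldimethylsilyloxy)-N-methoxy-N-methylhept-6-enamide F6. Aldehyde 9 with Ph3P=CH2 in THF should give 1,2-bis(benzyloxy)-5-ethenyl-3-methoxybenzene F7. Cross-metathesis of F6 with an excess of F7 (second-generation Hoveyda–Grubbs catalyst, CH2Cl2, 40 °C) should give 13 as its E isomer, where the route is rejoined.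

Further compounds
F1 | step 3 | (3S,5R)-3,5-bis(tert-butyldimethylsilyloxy)-1-(trimethylsilyloxy)cyclohex-1-ene | C[Si](C)(C)OC1=C[C@@H](O[Si](C)(C)C(C)(C)C)C[C@@H](O[Si](C)(C)C(C)(C)C)C1
F2 | step 3 | (3R,5S)-3,5-bis(tert-butyldimethylsilyloxy)-6-hydroxyhexanoic acid | OC[C@@H](O[Si](C)(C)C(C)(C)C)C[C@@H](O[Si](C)(C)C(C)(C)C)CC(=O)O
F3 | step 12 | (3S,5S)-7-[3,4-bis(benzyloxy)-5-methoxyphenyl]-3,5-bis(tert-butyldimethylsilyloxy)hept-6-en-1-ol (E/Z mixture) | COc1cc(C=C[C@@H](O[Si](C)(C)C(C)(C)C)C[C@@H](O[Si](C)(C)C(C)(C)C)CCO)cc(OCc2ccccc2)c1OCc1ccccc1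
F4 | step 12 | (3S,5S)-7-[3,4-bis(benzyloxy)-5-methoxyphenyl]-3,5-bis(tert-butyldimethylsilyloxy)hept-6-en-1-yl 4-methylbenzenesulfonate (E/Z mixture) | COc1cc(C=C[C@@H](O[Si](C)(C)C(C)(C)C)C[C@@H](O[Si](C)(C)C(C)(C)C)CCOS(=O)(=O)c2ccc(C)cc2)cc(OCc2ccccc2)c1OCc1ccccc1
F5 | step 12 | (3S,5S)-1-[3,4-bis(benzyloxy)-5-methoxyphenyl]-7-[4-(benzyloxy)phenyl]-3,5-bis(tert-butyldimethylsilyloxy)hept-1-ene (E/Z mixture) | COc1cc(C=C[C@@H](O[Si](C)(C)C(C)(C)C)C[C@@H](O[Si](C)(C)C(C)(C)C)CCc2ccc(OCc3ccccc3)cc2)cc(OCc2ccccc2)c1OCc1ccccc1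
F6 | step 9 | (3R,5S)-3,5-bis(tert-butyldimethylsilyloxy)-N-methoxy-N-methylhept-6-enamide | C=C[C@@H](O[Si](C)(C)C(C)(C)C)C[C@@H](O[Si](C)(C)C(C)(C)C)CC(=O)N(C)OC
F7 | step 9 | 1,2-bis(benzyloxy)-5-ethenyl-3-methoxybenzene | COc1cc(C=C)cc(OCc2ccccc2)c1OCc1ccccc1
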